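The ratio [C]/([B][R]) moves during a run, so I read it from the last readings of each run and carry it to a flask not yet run. Here C is intermediate C, B is intermediate B and R is the free reagent.

| setting | summer | dawn | noon | blue | violet |
|---|---|---|---|---|---|
| starting material | 0.67 M | 0.67 M | 0.67 M | 0.67 M | 0.67 M |
| reagent | 0.80 equiv | 1.4 equiv | 1.2 equiv | 1.60 equiv | 1.10 equiv |
| remark | run made earlier | run made earlier | run made earlier |  |  |
| time |  |  |  | 40 h | 40 h |

| run | time / h | intermediate C / % | intermediate A / % | starting material / % | intermediate B / % | target / % |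
|---|---|---|---|---|---|---|
| summer | 6.00 | 6.8 | 35.2 | 41.3 | 15.2 | 1.4 |
| summer | 12.0 | 15.5 | 42.0 | 19.9 | 21.2 | 1.7 |
| summer | 15.0 | 17.4 | 43.5 | 14.6 | 22.4 | 3.7 |
| summer | 25.0 | 19.6 | 46.6 | 8.3 | 22.6 | 3.4 |
| summer | 30.0 | 19.5 | 47.4 | 6.0 | 23.2 | 3.7 |
| dawn | 2.50 | 2.5 | 20.5 | 70.0 | 7.2 | 0.2 |
| dawn | 8.00 | 21.4 | 25.3 | 31.8 | 17.7 | 2.5 |
| dawn | 12.0 | 32.0 | 26.0 | 19.2 | 20.8 | 4.7 |
| dawn | 20.0 | 37.5 | 24.6 | 7.7 | 22.1 | 5.7 |
| dawn | 30.0 | 40.2 | 25.2 | 4.1 | 23.3 | 7.9 |
| noon | 6.00 | 12.0 | 27.7 | 42.7 | 15.5 | 1.6 |
| noon | 12.0 | 26.0 | 30.1 | 19.0 | 21.5 | 3.0 |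
| noon | 15.0 | 30.0 | 30.6 | 14.6 | 21.8 | 4.0 |
| noon | 25.0 | 32.2 | 31.1 | 7.0 | 22.9 | 6.5 |
| noon | 30.0 | 32.8 | 31.5 | 4.3 | 22.3 | 7.0 |

(each reading ± 0.5 percentage points)

- percentages count the starting material that a species holds: one homo dimer counts as two
- target is meant together with its crystals
- solid, in amounts per volume of the solution: crystals
- on the list of suspects stand: starting material <-> intermediate A; reagent + intermediate A <-> intermediate B; reagent + intermediate B -> target; reagent + intermediate B <-> intermediate C; crystals <-> target; 2 starting material -> homo dimer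

- which of these there is most of at the end, counted by the starting material in it, blue (intermediate C / intermediate A / target / intermediate B)
- which of these there is most of at the end, counted by the starting material in it, violet (intermediate C / intermediate A / target / intermediate B)
- how much there is at the end of the one of these that leads, in percent of the starting material charged: blue
- how much there is at the end of the one of these that leads, in percent of the starting material charged: violet

1. I count one reagent in intermediate B and two each in intermediate C and target. At the last dawn reading, 30.0 h, the ratio is 12.6 L mol⁻¹. I carry it as the ladder quotient, the reaction quotient of that step.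

2. The last summer and noon readings give 12.1 L mol⁻¹ and 12.1 L mol⁻¹. The dawn reading at 20.0 h gives 8.04 L mol⁻¹, so I use the quotient late in a run.

3. I bracket intermediate C in blue. I take intermediate B as at the last dawn reading, 23.3%, and put the reagent balance into the quotient, which gives one linear equation for intermediate C.

4. With no target the top is 54.5%. The floor is the last dawn reading, 40.2%, since blue has more reagent.

5. I tighten the top by granting blue at least the dawn target, 7.9%, which gives 48.2%. For the floor I scale that target generously, once by time and twice by charge, to 13.8%, which gives 43.5%.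

6. The forecast says intermediate C at 45% in blue, inside my bracket, and intermediate A at 37% in violet, which I did not bracket: “So C leads in blue and A leads in violet.”

7. Blue ends with intermediate C at 45.3%, and violet with intermediate A at 35.3%. Blue holds crystals 0% and homo dimer 0.151% at 40.0 h. In violet, the quotient times the reagent left, 13% of its charge, gives [C]/[B] = 1.20, and the flask shows 1.20.

    starting material ⇌ intermediate A (K = 7.81, k = 0.00254 min⁻¹)
    reagent + intermediate A ⇌ intermediate B (K = 7.20 L mol⁻¹, k = 0.00687 L mol⁻¹ min⁻¹)
    reagent + intermediate B → target (k = 8.15 × 10⁻⁴ L mol⁻¹ min⁻¹)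
    reagent + intermediate B ⇌ intermediate C (K = 11.6 L mol⁻¹, k = 0.00695 L mol⁻¹ min⁻¹)
    crystals ⇌ target, rate k5*(cs5 - [target]) while solid is left; crystals form when [target] > cs5 (solubility = 0.500 M, k = 0.0768 min⁻¹)
    2 starting material → homo dimer (k = 5.45 × 10⁻⁶ L mol⁻¹ min⁻¹)

8. Take the neighbour of violet with 4.40 equiv of reagent. If nearly all the starting material carries two reagent, the quotient gives [C]/[B] of about 20.2. The computed flask has intermediate C at 75.9% and intermediate B at 3.66%, a ratio of 20.7.

The readings stem from a simulated flask on assumed constants; scatter was added.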